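I choose to read these flasks by one concentration, the one at which ring closure takes over from dimerisation, and to leave the impurity aside at first.

    starting material → single ring (k1 = 0.010 /h)
    2 starting material → open dimer (k2 = 0.011 /M/h)
    starting material + open dimer → open trimer (k3 = 0.0072 /M/h)
    open dimer → ring dimer (k4 = 0.039 /h)
    starting material + protic impurity → quenched substrate (k5 = 0.034 /M/h)
    crystals ⇌ single ring, rate k6*(cs6 - [single ring]) while solid is left; crystals form when [single ring] > cs6 (cs6 = 1.3 M, k6 = 0.28 /h)

in all of them: starting material 2.0 M; time 3.0 d
- oak: protic impurity 0.150 M
- alder: protic impurity 0.300 M
- maple: protic impurity 0.600 M

- in percentages every species weighs as the starting material in it: one open dimer or ring dimer counts as two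
- in percentages every species weighs as the starting material in it: one open trimer counts as three
- for single ring the crystals are counted in
- two of one species on the left: rate k times its square, two consumed each time
- as a solid, counted per litre of solution: crystals
- "hardly changes" means that all values lie within two and a half points (for a concentration: within two and a half percent of the largest)
- run time (oak): 3.0 d

- share of single ring in all that became single ring or open dimer or open trimer or ring dimer for oak, alder, maple, in this order
- the course of these numbers from the first flask to the last (hardly changes / rises, then falls / rises all the way / falls all the way / falls, then rises)

**The crossing.** Let A be the concentration of starting material. Ring closure takes it at 0.010 /h times A, and dimerisation takes it at 0.0220 /M/h times A squared, so the two are equal at 0.455 M, the crossing concentration A_c. The quotient A/A_c is a selectivity factor, 4.4 at the start in oak. Of the starting material used by these two steps at any moment, the fraction A_c/(A + A_c) becomes single ring. Protic impurity does not appear in A_c.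

**The ladder.** In oak, as charged, open dimer closes to ring dimer with a half-life of 0.74 d. Starting material dimerises more slowly, with a first half-life of 0.947 d, so I expect ring dimer to collect what dimerisation starts. Open dimer's half-life towards open trimer is longer, 2.0 d. With ring closure and dimerisation reckoned by themselves, oak reaches A_c at 2.03 d, inside the run. Ring closure has a half-life of 2.9 d, and the quench is slower than every rung above in oak, at 5.7 d.

**My reckoning.** I sum that fraction with trimer and impurity left aside. Oak then holds 0.299 M of starting material at 3.0 d and 0.537 M of single ring, a share of 31.6 %. Carried to the last of the starting material, the sum gives 0.767 M of single ring, below the solubility of 1.3 M, so I expect no crystals. The ceiling share is 38.3 %. Since the flasks share one A_c, I commit to a row that hardly changes.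

**The forecast.** It gives 31.4 %, 32.1 % and 33.4 %, with the shape hardly changes. Its oak figure is slightly below mine. It holds that “the share is set by the first-order ring closure competing with the second-order dimerisation”.

**The result.** The simulation gives 31.1 %, 31.5 % and 32.4 %, with the shape hardly changes. These numbers belong to the time given. Run ten times as long, oak climbs from 31.1 % to 37.4 %. At the asked time oak still holds 13.1 % of its charge as starting material, below the crossing at 22.7 % of the charge, where ring closure leads. Maple has the same A_c and the same ceiling of 38.3 %, and run ten times as long it reaches 37.4 %.

The numbers are those of an exercise; the flask was simulated.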